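## The problem

Sideroxylonal C (19) is a 2-arylchroman: a pyran ring (O1, C2, C3, C4) fused to a phloroglucinol-derived ring A, with a second phloroglucinol ring B on C2, an isopropyl group on C3 and an isobutyl group on C4. Both aromatic rings end fully substituted, each with two formyl groups set between hydroxyl groups, so every bond to the rings is made next to two ortho substituents. The three contiguous stereocentres are (2R,3R,4R) and all-trans, so ring B, isopropyl and isobutyl can all sit equatorial on the half-chair. C3 and C4 carry only carbon and hydrogen, so no heteroatom can direct their formation. C4 must therefore come from an enantioselective C–C bond formation; it can then control C3 through allylic strain in an open-chain alkene, and the ring-closing transition state can place C2. The four aldehydes, the five phenols and the C2–O1 bond (a benzylic aryl ether next to an electron-rich ring, which ionises under acid) will not survive rough treatment, so the aldehydes and free phenols belong at the very end and the oxygens travel as methyl ethers. The enabling feature is that C2 lies between O1 and the electron-rich ring B and is therefore the carbon of an O-aryl oxocarbenium ion, while the isopropyl carbon on C3 can hold the positive charge left when a C3=C(CH3)2 alkene attacks C2. One cationic step can thus form O1–C2 and C2–C3, close the pyran ring and set C2 and C3 from C4.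

## Retrosynthesis

**Unmasking (19 ⇒ 18 ⇒ 16 ⇒ 15).** The five O–CH3 bonds of pentamethyl ether 18 are cut last; every methoxy group of 18 is ortho to a formyl group, which is the arrangement that BCl3 cleaves by chelation. The four aryl–CHO bonds are cut next, back to tetrabromide 16 and then to the formyl-free pentamethyl ether 15. The only free ring positions of 15 (C6, C8, C3′, C5′) each lie between two oxygen substituents, so bromination has no regiochemical choice. Bromine–lithium exchange followed by a formamide keeps the acid-labile C2–O1 bond in basic medium, which a fourfold Lewis-acid formylation would not. Compound 15 has no carbonyl group and no free phenol and is far easier to build.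

**Isopropyl group (15 ⇒ 14).** The methine C–H of the isopropyl group is cut to a C–Cl bond. Tertiary chloride 14 records where the positive charge of the ring closure ended; a radical chain reduction removes the chlorine without touching the stereocentres or the benzylic ether.

**Pyran ring (14 ⇒ 10 + 11).** O1–C2 and C2–C3 are cut together. The alternatives are cuts at O1–C8a or C4–C4a, which leave an open chain with three stereocentres to be built between two hindered rings. The chosen cut instead releases commercial 2,4,6-trimethoxybenzaldehyde (11) and aryl silyl ether 10, which has a single stereocentre and a trisubstituted alkene. The forward reaction must form the O-aryl oxocarbenium ion 12 from the silyl ether oxygen and the aldehyde, let the alkene attack C2 through C3 only, set C3 anti to isobutyl and C2 anti to C3, and deliver chloride to the tertiary cation 13. It must do this without Friedel–Crafts attack on ring A and without protic acid adding O1 to the alkene.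

**Alkene and silyl ether (10 ⇒ 8 ⇒ 7).** The C3=C double bond is traced to tertiary alcohol 8 by dehydration, and the O–Si bond to phenol 7. The alkene carbon that becomes the isopropyl carbon is the carbinol carbon of 7. The dehydration must be non-acidic, since acid would close 7 or 8 to a 2,2-dimethylchroman, and it should favour the trisubstituted alkene.

**Two methyl groups (7 ⇒ 5 ⇒ 4).** Both C–CH3 bonds of the carbinol are cut to lactone 5 (double Grignard addition), and 5 is the oxidation product of lactol 4. The stereocentre is β to the carbonyl group and cannot epimerise in either step.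

**C4 (4 ⇒ 1 + 2).** The C4–C4a bond is cut to 3,5-dimethoxyphenol (1) and (E)-5-methylhex-2-enal (2). An iminium-catalysed Friedel–Crafts alkylation ortho to the phenol, followed by hemiacetal formation, makes this bond and the only stereocentre that needs a chiral reagent. The enal carbons map onto the target as C1 → isopropyl carbon, C2 → C3, C3 → C4, and the remainder → isobutyl.

## Roads not taken

**Alternative 1: conjunctive cross-coupling with a boron handle on C3.** The cuts are C4–C4a and the C3–isopropyl bond. Isopropyllithium A4 and alkenylboronate A2 form an ate complex, which couples with aryl triflate A3 under a zerovalent palladium catalyst (from Pd(OAc)2 and a chiral ferrocenyl bisphosphine of the MandyPhos type). Aryl and isopropyl add anti across the (E)-alkene to give boronate A1.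
- Merits: two C–C bonds and both C3 and C4 arise in one catalytic step from three simple pieces. The relative configuration follows from the alkene geometry and the absolute one from the ligand, so C3 does not depend on substrate control. In that respect it is stronger than the chosen plan, where C3 relies on allylic strain.
- Weak points: a β-substituted alkenylboronate with a secondary alkyl migrating group tends to undergo direct coupling instead of the metallate shift. Triflate A3 is electron-rich and ortho,ortho-disubstituted. No ring closes: after A1, C2 with ring B must still be joined to a hindered secondary boronate by a stereospecific 1,2-migration, the C2 stereocentre set separately, the protecting group removed and O1–C2 closed.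
- Comparison: the chosen plan sets against the better C3 control of A1 a single cheap asymmetric step, ring closure, and C2 and C3 formed together.

**Alternative 2: SNAr ring closure activated by the formyl groups.** The cut is O1–C8a. The alkoxide of open-chain alcohol A6 displaces an ortho methoxy group of the diformyl-trimethoxyphenyl ring on C4 by addition–elimination and gives pentamethyl ether A5, which is identical with compound 18.
- Merits: the formyl groups are in place before the ring closes, so the late fourfold formylation, the weakest late step of the chosen plan, is avoided. The closure creates no stereocentre, needs no metal, and the two ortho methoxy groups are equivalent. The endgame from A5 is one step, clearly better than the chosen plan.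
- Weak points: the difficulty moves to A6. Three contiguous stereocentres must be built in an open chain between two fully substituted rings, with no ring to relay stereochemistry, and four aldehydes (or their masked forms) must pass through every C–C bond formation. An alkoxide in the presence of four aryl aldehydes also invites hydride transfer and addition.
- Comparison: the chosen plan trades a longer endgame for a front end that starts from three commercial compounds and sets two of the three stereocentres in the ring-forming step.

**Alternative 3: aryne oxy-arylation closed by Michael addition.** The cuts are O1–C8a and C4a–C4. The potassium alkoxide of hydroxy-enoate A8 adds to the aryne released by fluoride from silyl triflate A9, at the aryne carbon remote from the methoxy group. The aryl anion then adds 6-exo to the enoate and gives chroman ester A7.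
- Merits: two bonds and the ring form in one step, the aryne regiochemistry is reliable, and C2 and C3 come from well-developed aldol-type chemistry.
- Weak points: the secondary alkoxide of A8, flanked by a 2,6-dimethoxyaryl ring and an isopropyl group, is a poor nucleophile for the aryne. The aryl anion can be protonated before it cyclises. C4 is set only by substrate control in the Michael step. The acetate arm of A7 must still be turned into isobutyl (two methyl additions and a deoxygenation), which brings back the dehydration problem of the chosen plan. A8 needs its own asymmetric synthesis, and the bromination, formylation and demethylation endgame is unchanged.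
- Comparison: the alternative is equal in the late stages and longer before them. The chosen plan uses the alkene both as the nucleophile and as the source of the isopropyl group.

Key step: step 6

Assumptions on the chemistry:
- The sense of induction in step 1 follows the usual shielding model of diarylprolinol silyl ether iminium ions: the arene adds to the face of the (E)-iminium ion away from the diphenyl(silyloxy)methyl group, and the (S)-catalyst then gives (4R). If the opposite sense were found, the (R)-catalyst would be used.
- Enal 2 and aldehyde 11 are taken as articles of commerce.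

## Route

Step 1
Reactants: 1 3,5-dimethoxyphenol; 2 (E)-5-methylhex-2-enal
Product: 4 (4R)-4-isobutyl-5,7-dimethoxychroman-2-ol (both C2 epimers), via open-chain aldehyde 3 (not isolated)
Conditions: (S)-2-[diphenyl(trimethylsilyloxy)methyl]pyrrolidine (20 mol %), PhCO2H (20 mol %), toluene, 0 °C
Reagents that add atoms: none
Why: Iminium-catalysed asymmetric Friedel–Crafts alkylation of the electron-rich phenol at the position ortho to OH, made irreversible by hemiacetal formation of aldehyde 3 with the neighbouring hydroxyl; the bulky group of the (S)-catalyst shields one face of the (E)-iminium ion, so the arene adds to the other face of the enal β-carbon and C4 should form as (R).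

Step 2
Reactants: 4 (4R)-4-isobutyl-5,7-dimethoxychroman-2-ol
Product: 5 (4R)-4-isobutyl-5,7-dimethoxychroman-2-one
Conditions: pyridinium chlorochromate (C5H5NH[CrO3Cl]), powdered 4 Å molecular sieves, CH2Cl2, rt
Reagents that add atoms: none
Why: Chromate oxidation of a lactol to the lactone, the standard follow-up for 4-substituted chroman-2-ols; C4 is β to the new carbonyl group and is not touched.

Step 3
Reactants: 5 (4R)-4-isobutyl-5,7-dimethoxychroman-2-one
Product: 7 2-[(4R)-2-hydroxy-2,6-dimethylheptan-4-yl]-3,5-dimethoxyphenol, via methyl ketone 6 (not isolated)
Conditions: MeMgBr (4 equiv), THF, 0 °C to rt; aq. NH4Cl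
Reagents that add atoms: methylmagnesium bromide, C[Mg]Br
Why: Double Grignard addition to an aryl ester: the first equivalent expels the phenoxide and gives ketone 6, which is more electrophilic than the lactone and takes the second; the near-neutral quench avoids acid-induced closure of 7 to a 2,2-dimethylchroman.

Step 4
Reactants: 7 2-[(4R)-2-hydroxy-2,6-dimethylheptan-4-yl]-3,5-dimethoxyphenol
Product: 8 (4R)-4-[2,4-dimethoxy-6-(trimethylsilyloxy)phenyl]-2,6-dimethylheptan-2-ol
Conditions: Me3SiCl (1.1 equiv), Et3N, CH2Cl2, 0 °C; filtration, evaporation, no chromatography
Reagents that add atoms: chlorotrimethylsilane, C[Si](C)(C)Cl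
Why: O-silylation under amine base without a nucleophilic catalyst is much faster at the phenol than at the hindered tertiary alcohol, so the monosilyl ether should form selectively; the labile aryl silyl ether is carried on under anhydrous conditions.

Step 5
Reactants: 8 (4R)-4-[2,4-dimethoxy-6-(trimethylsilyloxy)phenyl]-2,6-dimethylheptan-2-ol
Product: 10 {2-[(4R)-2,6-dimethylhept-2-en-4-yl]-3,5-dimethoxyphenoxy}trimethylsilane, via tertiary sulfamate ester 9 (not isolated)
Conditions: methyl N-(triethylammoniosulfonyl)carbamate (Burgess reagent, 1.5 equiv), benzene, 50 °C; filtration through Et3N-deactivated silica (pentane)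
Reagents that add atoms: none
Why: Burgess dehydration: sulfamate ester 9 loses the sulfamate with intramolecular removal of a syn β-hydrogen under neutral conditions, and tertiary carbinols give mainly the more substituted (Zaitsev) alkene; no protic acid is set free, so the aryl silyl ether should survive and O1 should not add to the incipient cation; C4 is not involved.

Step 6
Reactants: 10 {2-[(4R)-2,6-dimethylhept-2-en-4-yl]-3,5-dimethoxyphenoxy}trimethylsilane; 11 2,4,6-trimethoxybenzaldehyde
Product: 14 (2R,3R,4R)-3-(2-chloropropan-2-yl)-4-isobutyl-5,7-dimethoxy-2-(2,4,6-trimethoxyphenyl)chroman, via oxocarbenium ion 12 (not isolated), via tertiary carbocation 13 (not isolated)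
Conditions: SnCl4 (1.5 equiv), 2,6-di-tert-butyl-4-methylpyridine (0.3 equiv), CH2Cl2, −78 °C; aq. NaHCO3 at −78 °C
Reagents that add atoms: tin tetrachloride (SnCl4), Cl[Sn](Cl)(Cl)Cl
Why: SnCl4 binds aldehyde 11, the silyl ether oxygen of 10 adds to the activated carbonyl group, the silyl group moves to the former carbonyl oxygen and the stannylated silanolate leaves, which gives the (E)-O-aryl oxocarbenium ion 12, stabilised by O1 and by the trimethoxyphenyl ring. The closest known reaction type is the Prins cyclisation of oxocarbenium ions made from silyl ethers and aldehydes with halide termination, together with the Prins closure of ortho-alkenylphenols to chromans. The pyran ring closes when alkene carbon C3 attacks C2 in a chair-like six-membered transition state in which the O1=C2 unit is endocyclic and the C3=C double bond is exocyclic (6-exo with respect to the alkene); attack through C3 is the Markovnikov mode and leaves tertiary cation 13, which takes chloride from the chlorostannate to give 14. C3 is controlled by C4: allylic 1,3-strain against the cis methyl group keeps C4–H in the alkene plane, so the face of C3 reached by the electrophile tethered through ring A is the one anti to isobutyl, hence 3,4-trans. C2 is controlled by the oxocarbenium geometry: in the (E)-ion ring B is anti to ring A and therefore equatorial in the chair, hence 2,3-trans, and the all-equatorial chroman is also the thermodynamic isomer should C2–C3 formation be reversible. The step needs O-attack and intramolecular alkene capture to beat Friedel–Crafts alkylation at C6 or C8 of ring A and proton-induced addition of O1 to the alkene; the silyl ether and the hindered pyridine keep protic acid out, the low temperature and the weak electrophilicity of the triply donor-substituted, doubly ortho-substituted aldehyde slow intermolecular arylation, and the tether makes alkene capture fast.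

Step 7
Reactants: 14 (2R,3R,4R)-3-(2-chloropropan-2-yl)-4-isobutyl-5,7-dimethoxy-2-(2,4,6-trimethoxyphenyl)chroman
Product: 15 (2R,3R,4R)-4-isobutyl-3-isopropyl-5,7-dimethoxy-2-(2,4,6-trimethoxyphenyl)chroman
Conditions: (Me3Si)3SiH (1.5 equiv), AIBN (0.2 equiv), toluene, 85 °C
Reagents that add atoms: none
Why: Radical chain dehalogenation: the silyl radical abstracts chlorine from the tertiary chloride and the tertiary alkyl radical takes hydrogen from the silane; the radical carbon is not a stereocentre and the neutral medium leaves the benzylic ether intact.

Step 8
Reactants: 15 (2R,3R,4R)-4-isobutyl-3-isopropyl-5,7-dimethoxy-2-(2,4,6-trimethoxyphenyl)chroman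
Product: 16 (2R,3R,4R)-6,8-dibromo-2-(3,5-dibromo-2,4,6-trimethoxyphenyl)-4-isobutyl-3-isopropyl-5,7-dimethoxychroman
Conditions: NBS (4.2 equiv), MeCN, 0 °C to rt, dark
Reagents that add atoms: N-bromosuccinimide, O=C1CCC(=O)N1Br
Why: Electrophilic aromatic bromination: the only free ring positions (C6, C8, C3′, C5′) each lie between two oxygen substituents and should all react, and the by-product is neutral succinimide, so the C2–O1 bond is not exposed to acid.

Step 9
Reactants: 16 (2R,3R,4R)-6,8-dibromo-2-(3,5-dibromo-2,4,6-trimethoxyphenyl)-4-isobutyl-3-isopropyl-5,7-dimethoxychroman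
Product: 18 (2R,3R,4R)-2-(3,5-diformyl-2,4,6-trimethoxyphenyl)-4-isobutyl-3-isopropyl-5,7-dimethoxychroman-6,8-dicarbaldehyde, via tetralithiated chroman 17 (not isolated)
Conditions: t-BuLi (8.4 equiv), THF, −78 °C; DMF (12 equiv), −78 to 0 °C; aq. NH4Cl
Reagents that add atoms: N,N-dimethylformamide, CN(C)C=O
Why: Bromine–lithium exchange (two equivalents of t-BuLi per bromide) gives aryllithium 17, each carbanion flanked and stabilised by two oxygen substituents, and Bouveault formylation with DMF gives hemiaminal alkoxides that release the aldehydes on work-up; the basic medium is safe for the chroman ether and the stereocentres.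

Step 10
Reactants: 18 (2R,3R,4R)-2-(3,5-diformyl-2,4,6-trimethoxyphenyl)-4-isobutyl-3-isopropyl-5,7-dimethoxychroman-6,8-dicarbaldehyde
Product: 19 sideroxylonal C, (2R,3R,4R)-2-(3,5-diformyl-2,4,6-trihydroxyphenyl)-5,7-dihydroxy-4-isobutyl-3-isopropylchroman-6,8-dicarbaldehyde
Conditions: BCl3 (15 equiv), CH2Cl2, −78 to 0 °C; H2O
Reagents that add atoms: none
Why: Chelation-assisted Lewis-acid ether cleavage: BCl3 held between a formyl oxygen and the ortho methoxy oxygen delivers chloride to the methyl group, and all five methoxy groups are ortho to a formyl group; the ring ether is a secondary benzylic ether on a now electron-poor diformyl ring and should ionise less readily, and no stereocentre takes part.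

## Compound list

1 | 3,5-dimethoxyphenol | COc1cc(O)cc(OC)c1 | starting material
2 | (E)-5-methylhex-2-enal | CC(C)C/C=C/C=O | starting material
3 | (3R)-3-(2-hydroxy-4,6-dimethoxyphenyl)-5-methylhexanal | CC(C)C[C@H](CC=O)c1c(O)cc(OC)cc1OC | intermediate (not isolated)
4 | (4R)-4-isobutyl-5,7-dimethoxychroman-2-ol (both C2 epimers) | CC(C)C[C@H]1c2c(OC)cc(OC)cc2OC(O)C1 | intermediate
5 | (4R)-4-isobutyl-5,7-dimethoxychroman-2-one | CC(C)C[C@H]1c2c(OC)cc(OC)cc2OC(=O)C1 | intermediate
6 | (4R)-4-(2-hydroxy-4,6-dimethoxyphenyl)-6-methylheptan-2-one (present as its bromomagnesium phenoxide) | CC(C)C[C@H](CC(C)=O)c1c(O)cc(OC)cc1OC | intermediate (not isolated)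
7 | 2-[(4R)-2-hydroxy-2,6-dimethylheptan-4-yl]-3,5-dimethoxyphenol | CC(C)C[C@H](CC(C)(C)O)c1c(O)cc(OC)cc1OC | intermediate
8 | (4R)-4-[2,4-dimethoxy-6-(trimethylsilyloxy)phenyl]-2,6-dimethylheptan-2-ol | CC(C)C[C@H](CC(C)(C)O)c1c(OC)cc(OC)cc1O[Si](C)(C)C | intermediate
9 | triethylammonium salt of methyl N-({(4R)-4-[2,4-dimethoxy-6-(trimethylsilyloxy)phenyl]-2,6-dimethylheptan-2-yl}oxysulfonyl)carbamate | CC(C)C[C@H](CC(C)(C)OS(=O)(=O)[N-]C(=O)OC)c1c(OC)cc(OC)cc1O[Si](C)(C)C.CC[NH+](CC)CC | intermediate (not isolated)
10 | {2-[(4R)-2,6-dimethylhept-2-en-4-yl]-3,5-dimethoxyphenoxy}trimethylsilane | CC(C)C[C@H](C=C(C)C)c1c(OC)cc(OC)cc1O[Si](C)(C)C | intermediate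
11 | 2,4,6-trimethoxybenzaldehyde | COc1cc(OC)c(C=O)c(OC)c1 | starting material
12 | (E)-{2-[(4R)-2,6-dimethylhept-2-en-4-yl]-3,5-dimethoxyphenyl}[(2,4,6-trimethoxyphenyl)methylidene]oxonium | CC(C)C[C@H](C=C(C)C)c1c(OC)cc(OC)cc1/[O+]=C/c1c(OC)cc(OC)cc1OC | intermediate (not isolated)
13 | 2-[(2R,3R,4R)-4-isobutyl-5,7-dimethoxy-2-(2,4,6-trimethoxyphenyl)chroman-3-yl]propan-2-ylium | CC(C)C[C@H]1c2c(OC)cc(OC)cc2O[C@@H](c2c(OC)cc(OC)cc2OC)[C@@H]1[C+](C)C | intermediate (not isolated)
14 | (2R,3R,4R)-3-(2-chloropropan-2-yl)-4-isobutyl-5,7-dimethoxy-2-(2,4,6-trimethoxyphenyl)chroman | CC(C)C[C@H]1c2c(OC)cc(OC)cc2O[C@@H](c2c(OC)cc(OC)cc2OC)[C@@H]1C(C)(C)Cl | intermediate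
15 | (2R,3R,4R)-4-isobutyl-3-isopropyl-5,7-dimethoxy-2-(2,4,6-trimethoxyphenyl)chroman | CC(C)C[C@H]1c2c(OC)cc(OC)cc2O[C@@H](c2c(OC)cc(OC)cc2OC)[C@@H]1C(C)C | intermediate
16 | (2R,3R,4R)-6,8-dibromo-2-(3,5-dibromo-2,4,6-trimethoxyphenyl)-4-isobutyl-3-isopropyl-5,7-dimethoxychroman | CC(C)C[C@H]1c2c(OC)c(Br)c(OC)c(Br)c2O[C@@H](c2c(OC)c(Br)c(OC)c(Br)c2OC)[C@@H]1C(C)C | intermediate
17 | (2R,3R,4R)-6,8-dilithio-2-(3,5-dilithio-2,4,6-trimethoxyphenyl)-4-isobutyl-3-isopropyl-5,7-dimethoxychroman | CC(C)C[C@H]1c2c(OC)c([Li])c(OC)c([Li])c2O[C@@H](c2c(OC)c([Li])c(OC)c([Li])c2OC)[C@@H]1C(C)C | intermediate (not isolated)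
18 | (2R,3R,4R)-2-(3,5-diformyl-2,4,6-trimethoxyphenyl)-4-isobutyl-3-isopropyl-5,7-dimethoxychroman-6,8-dicarbaldehyde | CC(C)C[C@H]1c2c(OC)c(C=O)c(OC)c(C=O)c2O[C@@H](c2c(OC)c(C=O)c(OC)c(C=O)c2OC)[C@@H]1C(C)C | intermediate
19 | sideroxylonal C, (2R,3R,4R)-2-(3,5-diformyl-2,4,6-trihydroxyphenyl)-5,7-dihydroxy-4-isobutyl-3-isopropylchroman-6,8-dicarbaldehyde | CC(C)C[C@H]1c2c(O)c(C=O)c(O)c(C=O)c2O[C@@H](c2c(O)c(C=O)c(O)c(C=O)c2O)[C@@H]1C(C)C | target

## Step count and least certain steps

Total: 10 steps. Longest linear sequence: 10 steps (1 and 2 to 19); aldehyde 11 enters at step 6.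

**Step 6 (key step).**
- What may go wrong: Friedel–Crafts attack of the tin-activated aldehyde on C6 or C8 of ring A instead of O-attack; loss of the silyl group followed by acid-induced addition of O1 to the alkene; capture of the tertiary cation by a neighbouring methoxy oxygen, or its loss of a proton, instead of chloride transfer; erosion of the 2,3-selectivity if the chair is not well organised.
- Fallback: the oxocarbenium ion is made in two stages, so that no free aldehyde meets the Lewis acid. Setting out from 10, the silyl group is removed (K2CO3, MeOH) to give 2-[(4R)-2,6-dimethylhept-2-en-4-yl]-3,5-dimethoxyphenol F1. Aldehyde 11 is converted with trimethyl orthoformate and a trace of acid into 2-(dimethoxymethyl)-1,3,5-trimethoxybenzene F2. F1 and F2 are joined by acetal exchange (pyridinium p-toluenesulfonate, removal of methanol) to the mixed O-aryl O-methyl acetal 1-{[2-[(4R)-2,6-dimethylhept-2-en-4-yl]-3,5-dimethoxyphenoxy](methoxy)methyl}-2,4,6-trimethoxybenzene F3. SnCl4 with the hindered pyridine at −78 °C then ionises F3 to the same ion 12, and the route is rejoined at 14.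

**Step 5.**
- What may go wrong: removal of a methyl hydrogen instead of a C3 hydrogen gives the isopropenyl isomer, which cannot close the six-membered ring in step 6 and is only a spectator there; the aryl silyl ether may be lost, or O1 may take part in the ionising sulfamate and close a 2,2-dimethylchroman.
- Fallback: setting out from 7, the phenol is acetylated (Ac2O, Et3N) to 2-[(4R)-2-hydroxy-2,6-dimethylheptan-4-yl]-3,5-dimethoxyphenyl acetate F4, whose ester oxygen is not nucleophilic. Acid-catalysed dehydration under equilibrating conditions (catalytic TsOH, toluene, 80 °C), where the trisubstituted alkene predominates, gives 2-[(4R)-2,6-dimethylhept-2-en-4-yl]-3,5-dimethoxyphenyl acetate F5. Methanolysis (K2CO3, MeOH) gives the phenol F1 already described, and silylation as in step 4 rejoins the route at 10.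

**Step 1.**
- What may go wrong: alkylation para to the hydroxyl group, double alkylation, or low facial selectivity with a β-alkyl enal.
- Fallback: a conjugate addition in which the alkyl group, not the arene, is the nucleophile. Setting out from 1, hydroarylation–lactonisation with ethyl propiolate (Pd(OAc)2, CF3CO2H) gives 5,7-dimethoxycoumarin F6, which can also be bought. Copper-catalysed asymmetric conjugate addition of isobutylmagnesium bromide (CuBr·SMe2, chiral ferrocenyl bisphosphine, −78 °C), with the ligand enantiomer chosen for (R), rejoins the route at 5 and replaces steps 1 and 2.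

**Step 9.**
- What may go wrong: incomplete fourfold exchange, or protonation of partly lithiated species, would leave under-formylated material that is hard to separate.
- Fallback: electrophilic formylation in place of the organolithium route. Setting out from 15, Rieche formylation (Cl2CHOMe, TiCl4, CH2Cl2, low temperature, excess reagent) at the four activated positions rejoins the route at 18 and also bypasses step 8. No new compound arises (entry F0). The price is exposure of the C2–O1 bond to a Lewis acid, tolerable only because the all-trans arrangement is the thermodynamic one.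

**Step 10.**
- What may go wrong: incomplete cleavage of the last methyl ether on a ring that is already a boron chelate, or BCl3-assisted opening of the O1–C2 bond with epimerisation at C2.
- Fallback: nucleophilic demethylation in place of the Lewis-acid cleavage. Setting out from 18, sodium ethanethiolate in DMF at elevated temperature attacks the methyl groups by SN2 (the phenoxides are stabilised by the ortho and para formyl groups) and rejoins the route at 19 after acidification. No new compound arises (entry F0).

## Further compounds

F1 | step 6 | 2-[(4R)-2,6-dimethylhept-2-en-4-yl]-3,5-dimethoxyphenol | CC(C)C[C@H](C=C(C)C)c1c(O)cc(OC)cc1OC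
F2 | step 6 | 2-(dimethoxymethyl)-1,3,5-trimethoxybenzene | COC(OC)c1c(OC)cc(OC)cc1OC
F3 | step 6 | 1-{[2-[(4R)-2,6-dimethylhept-2-en-4-yl]-3,5-dimethoxyphenoxy](methoxy)methyl}-2,4,6-trimethoxybenzene (both acetal epimers) | CC(C)C[C@H](C=C(C)C)c1c(OC)cc(OC)cc1OC(OC)c1c(OC)cc(OC)cc1OC
F4 | step 5 | 2-[(4R)-2-hydroxy-2,6-dimethylheptan-4-yl]-3,5-dimethoxyphenyl acetate | CC(C)C[C@H](CC(C)(C)O)c1c(OC)cc(OC)cc1OC(C)=O
F5 | step 5 | 2-[(4R)-2,6-dimethylhept-2-en-4-yl]-3,5-dimethoxyphenyl acetate | CC(C)C[C@H](C=C(C)C)c1c(OC)cc(OC)cc1OC(C)=O
F6 | step 1 | 5,7-dimethoxycoumarin | COc1cc(OC)c2ccc(=O)oc2c1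
F0 | step 9 | none | none
F0 | step 10 | none | none
A1 | alternative 1 | 2-[(3R,4R)-4-[2,4-dimethoxy-6-(methoxymethoxy)phenyl]-2,6-dimethylheptan-3-yl]-4,4,5,5-tetramethyl-1,3,2-dioxaborolane | CC(C)C[C@H]([C@H](B1OC(C)(C)C(C)(C)O1)C(C)C)c1c(OC)cc(OC)cc1OCOC
A2 | alternative 1 | 4,4,5,5-tetramethyl-2-[(E)-4-methylpent-1-en-1-yl]-1,3,2-dioxaborolane | CC(C)C/C=C/B1OC(C)(C)C(C)(C)O1
A3 | alternative 1 | 2,4-dimethoxy-6-(methoxymethoxy)phenyl trifluoromethanesulfonate | COCOc1cc(OC)cc(OC)c1OS(=O)(=O)C(F)(F)F
A4 | alternative 1 | isopropyllithium | [Li]C(C)C
A5 | alternative 2 | sideroxylonal C pentamethyl ether (identical with 18) | CC(C)C[C@H]1c2c(OC)c(C=O)c(OC)c(C=O)c2O[C@@H](c2c(OC)c(C=O)c(OC)c(C=O)c2OC)[C@@H]1C(C)C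
A6 | alternative 2 | (1R,2R,3R)-1,3-bis(3,5-diformyl-2,4,6-trimethoxyphenyl)-2-isopropyl-5-methylhexan-1-ol | CC(C)C[C@H]([C@@H](C(C)C)[C@@H](O)c1c(OC)c(C=O)c(OC)c(C=O)c1OC)c1c(OC)c(C=O)c(OC)c(C=O)c1OC
A7 | alternative 3 | methyl 2-[(2R,3R,4R)-3-isopropyl-5,7-dimethoxy-2-(2,4,6-trimethoxyphenyl)chroman-4-yl]acetate | COC(=O)C[C@H]1c2c(OC)cc(OC)cc2O[C@@H](c2c(OC)cc(OC)cc2OC)[C@@H]1C(C)C
A8 | alternative 3 | methyl (2E,4R,5R)-5-hydroxy-4-isopropyl-5-(2,4,6-trimethoxyphenyl)pent-2-enoate | COC(=O)/C=C/[C@@H](C(C)C)[C@@H](O)c1c(OC)cc(OC)cc1OC
A9 | alternative 3 | 3,5-dimethoxy-2-(trimethylsilyl)phenyl trifluoromethanesulfonate | COc1cc(OC)c([Si](C)(C)C)c(OS(=O)(=O)C(F)(F)F)c1
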